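A small charge of substrate, 0.050 M, stands against 0.0600 M of activator at 20 °C, and we ask what its ring will be at 20 h and which remedy pays.

| flask | substrate | activator | temperature | remark | time |
|---|---|---|---|---|---|
| north-west | 0.050 M | 0.060 M | 20 °C | the very flask that is asked about, followed so far |  |
| south-west | 0.075 M | 0.060 M | 15 °C | run made earlier |  |
| flask | 0.050 M | 0.0600 M | 20 °C |  | 20 h |

- north-west (time / h: ring / %, substrate / %): 2.50: 35.6, 5.6; 5.00: 32.1, 1.0; 6.00: 32.5, 0.4; 10.0: 32.1, 0; 12.0: 32.0, 0.2; 15.0: 32.6, 0.1
- south-west (time / min: ring / %, substrate / %): 6.00: 0.8, 85.4; 20.0: 7.4, 64.1; 30.0: 12.2, 54.5; 50.0: 22.0, 41.6; 80.0: 29.1, 32.0; 90.0: 31.1, 29.2; 120: 31.9, 25.0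

(scatter of a reading: 0.3 percentage points)

- maple: at 20 h add activator, 100% of the amount charged, then wait 40 h
- elm: at 20 h raise the temperature by 25 K, then wait 40 h
- alder: at 20 h take out 90% of the ring then present, then wait 40 h
- cedar: change nothing and wait 40 h more

- what is taken out of ring is counted as made
- the earlier runs were read with a standard deviation of 0.3 percentage points
- additions bring no volume worth counting

- ring, in percent of the substrate first charged, at 20 h
- the remedy with the largest gain of ring, or "none" below 2 percentage points (maple / elm / alder / cedar / none)
- ring present, with what was taken out counted in, in percent of the substrate first charged, after alder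
- ring present, with what was taken out counted in, in percent of the substrate first charged, after cedar

We follow the rate, not the amounts, and take the fractional rate of substrate loss per hour. In the north-west run it averages 1.15 /h up to 2.50 h, then slows to 0.689 /h up to 5.00 h, a slowing that these readings show. We take substrate to be pseudo-first-order in the activator left, with one activator per substrate, so substrate is the limiting reagent. The first half of the substrate then slows the rate by a factor 1.71, and the remaining half by 3.50, together 6.00.

Joining the two ends, we take the later stretch as a rough stand-in for the slow end, and we put no number on the start. The slowing is bounded, so the rate does not fall to zero. That gives the quantity we carry, the end half-life, the half-life of substrate once the activator has sunk towards its floor: 1.01 h.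

From the reading of 0.4% substrate at 6.00 h, about 13.9 end half-lives pass before 20 h, so we expect no gain from maple or cedar. We put ring at the mean of the last readings, 32.2%. The rates say nothing about alder or elm.

The forecast gives 32.3% now, 52% after alder, 32.3% after cedar, and names alder as best, holding that “Warming would probably shift the balance only slightly”.

    substrate + activator → activated form (k = 0.790 /M/min, Ea = 72.0 kJ/mol)
    substrate + activated form → open dimer (k = 0.150 /M/min, Ea = 54.0 kJ/mol)
    activated form → ring (k = 0.0450 /min, Ea = 93.0 kJ/mol)
    ring ⇌ isomer of the product (K = 1.80, k = 0.0170 /min, Ea = 95.0 kJ/mol, ΔH = −42.0 kJ/mol)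
    (constants at 20 °C)

The flask gives 32.4% at 20 h, and the best remedy is elm, not alder: elm gains 30 percentage points, more than the 19 points of alder, which reaches 51.1%. Cedar's 40 h are 39.6 end half-lives and gain 0 points. In the neighbour flask kept at 5 °C, the 1.31% substrate left at 20 h means a mean half-life of 3.20 h, longer than our end half-life by a factor 3.17.

All runs are simulated for substances that don't exist.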